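## Structural features

The target is a monocyclic 3,4-seco-drimane: a cyclohex-3-ene (ring atoms C1 to C6) with a quaternary C1 bearing a methyl group and a 2-carboxyethyl chain, a C2 bearing a CH2–O link to C7 of a coumarin, a vinylic methyl on C3 (C3=C4), a CH2 at C5 and an isopropenyl group on C6. The stereocentres C6, C1 and C2 are contiguous and all R; the isopropenyl group, the C1 methyl and the C2 aryloxymethyl group lie on one face of the ring, the acid chain alone on the other. Fragile groups are the coumarin lactone with its conjugated alkene (strong base, hydride, nucleophiles), the two isolated alkenes (acid, boranes, oxidants), the allylic C2–H (lost if C3=C4 migrates) and the free acid. The real difficulty is the quaternary C1 wedged between two stereocentres, together with attaching the oxygenated carbon at C2 cis to the C1 methyl in a molecule whose isopropenyl group reacts like any exocyclic alkene that could serve as precursor of that carbon. The feature the key step exploits: the central isopropenyl carbon and ring carbon C4 are 1,3-related through C6 and C5, so a bond between them, with C3=C4 moved out to an exocyclic C3=CH2, turns the methylcyclohexene/isopropenyl pair into a 2-methylidene-6,6-dimethylbicyclo[3.1.1]heptane (pinane) skeleton. In that bicycle (primed locants) C4', C3', C2', C1', C7', C5' are ring C1, C2, C3, C4, C5, C6 and C6' is the isopropenyl carbon; (1S,5S)-verbenone already holds the C6 stereocentre (C5'), the C1 methyl (on C4') and an enone through which the two missing carbon substituents can enter under control of the CMe2 bridge.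

## Logic of the disconnections

**16 from 14 by way of 15.** No skeletal bond is cut; the carboxyl carbon is carried as a silyl-protected primary alcohol. The reason is that an acid or ester would not survive the organometallic steps, whereas the silyl ether is inert to all of them. The demand on the forward steps is desilylation without lactone opening and an oxidation that spares two alkenes and an aryl ether.

**14 from 13 (key disconnection).** In one sentence, the route is a cobalt-hydride-triggered radical ring-opening isomerisation of the methylidene-bicyclo[3.1.1]heptane 13, which releases the whole carbocyclic half of the target. Backwards, the bond C1'–C6' (ring C4 to the isopropenyl carbon) is made, the C3=C4 bond becomes exocyclic and one hydrogen is moved. The gain is that the trisubstituted ring alkene and the isopropenyl group collapse into one cyclobutane and one exocyclic alkene, so both alkenes are absent while C2 is built. The three stereocentres become C5', C4' and C3' of a rigid bicycle whose two faces differ by a CMe2 bridge against a CH2 bridge. The demand is scission of C1'–C6' only, termination as isopropenyl and not isopropylidene, and no loss of the C3'–H or of the coumarin alkene.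

**13 from 12.** The exocyclic C2'=CH2 bond is traced back to a C2'–O bond and a methyl C–H bond. A tertiary carbinol is chosen because, unlike a C2' ketone, it leaves the neighbouring C3' stereocentre non-epimerisable. The demand is elimination toward the methyl group only.

**12 from 10 and 11.** The O–CH2 bond between the coumarin oxygen and the C3' side-chain carbon is cut. This is the convergent point: the aryl ether also serves as protection of the primary alcohol. The demand is substitution at a β-branched primary carbon with the tertiary alcohol left alone.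

**10 from 8.** The C–O bond of the CH2OH carbon and the C3'–H bond are cut (anti-Markovnikov hydration of an exocyclic alkene). This is the step that sets ring C2. The simplification is that C3' becomes sp2 and no alkene other than the one to be functionalised is present. The demand is hydrogen delivery to C3' from the face anti to the CMe2 bridge.

**8 from 7, and 7 from 4.** The C2'–CH3 bond is cut (carbonyl addition), then the C3'=CH2 bond (α-methylenation of an enol ether). Both carbons are introduced at the only enolisable and the only electrophilic position of the bicycle, so no regiochemical question arises. The demand is 1,2-addition rather than 1,4-addition to an exocyclic enone.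

**4 from 1 and 2 (via 3).** The C4'–CH2 bond of the chain is cut. Conjugate addition to the enone of 1 makes the quaternary centre in the first step from two purchased compounds. The demand is attack on a β,β-disubstituted enone from the face anti to the CMe2 bridge, which places the chain trans and the resident methyl cis to the future isopropenyl group.

## Other disconnections considered

**Alternative 1:** (the first to come to mind) Cut the C1–CH3, C1–chain and C2–CH2O bonds and start from (S)-carvone, whose ring, vinylic methyl, alkene and isopropenyl group map directly onto the target. The forward key step is two successive alkylations of the kinetic α'-enolate (iodomethane, then methyl acrylate anti to the isopropenyl group) to give A1, followed by one-carbon homologation of the carbonyl to aldehyde A2, reduction and etherification. The chosen plan is preferred for three reasons: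
- The carbonyl of A1 sits between a quaternary carbon and a methyl-bearing sp2 carbon, so Wittig-type homologation is expected to be sluggish.
- The C2 stereocentre would be born as an epimerisable β,γ-unsaturated aldehyde that can slip into conjugation, with only a modest thermodynamic bias.
- Any hydroboration-based homologation cannot distinguish the new exocyclic alkene from the isopropenyl group, and the ester has to be told apart from the aldehyde. In the chosen plan both alkenes are latent while C2 is set by kinetic reagent approach on a rigid bicycle.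

**Alternative 2:** Cut nothing in the ring but rejoin the isopropenyl carbon to the carboxyl carbon, i.e. regard the target as a ring-A-cleaved drimane. The forward key steps are Lewis-acid polyene cyclisation of the (R)-epoxide A3 of farnesyl umbelliferyl ether, oxidation to the bicyclic 3-ketone A4, and Beckmann fragmentation of its oxime to the seco-nitrile A5, then hydrolysis. The chosen plan is preferred for four reasons:
- The cyclisation must set four stereocentres (one is then destroyed) and choose one of three alkene positions on termination.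
- The allylic aryl ether of A3 can ionise under the Lewis acid.
- The required 10R series is the mirror image of the cheap drimane pool (sclareolide), so no pool material shortens the route.
- Nitrile hydrolysis is harsh for the coumarin lactone. Step economy is also worse (an enantioselective epoxidation of a triene comes first).

**Alternative 3:** Cut the C2–CH2O bond by [2,3]-sigmatropic logic. The forward key step is a Wittig–Still rearrangement of the stannylmethyl ether A6 (from cis-selective reduction of enone A7 and O-alkylation): tin–lithium exchange, then a suprafacial shift that delivers CH2OH to C2 on the face of the breaking C–O bond and leaves the alkene at C3=C4. The stereochemical logic is sound (1,3-chirality transfer, cis to isopropenyl). However, A7 carries the quaternary carbon γ to its carbonyl and is therefore not an alkylation product of carvone. It would need its own enantioselective annulation or a Diels–Alder reaction in which the diene substituents direct in opposite senses. The route also uses stoichiometric tin and carries the isopropenyl group throughout. The chosen plan obtains the quaternary centre in one step from a purchased enone.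

Key step: step 7

Remark 1: bicyclic intermediates keep the verbenone atom numbering (C1' bridgehead next to C2', C6' = CMe2 bridge, C7' = CH2 bridge), also where lowest-locant rules would renumber. The C5' descriptor changes from S in 1 to R in 4 only through a change of CIP priorities.

Remark 2: the levorotatory commercial verbenone is taken to be the (1S,5S) enantiomer and is assumed enantiopure (if necessary made by allylic oxidation of high-ee (−)-α-pinene). The descriptor, not the sign, defines the starting material.

Remark 3: Co(tBu4-salen)Cl stands for chloro[N,N'-bis(3,5-di-tert-butylsalicylidene)ethane-1,2-diaminato]cobalt, C32H46ClCoN2O2, a trivalent cobalt complex.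

## Steps

Step 1
Reactants: 1 (1S,5S)-4,6,6-trimethylbicyclo[3.1.1]hept-3-en-2-one ((−)-verbenone); 2 (3-bromopropoxy)(tert-butyl)dimethylsilane
Product: 4 (1S,4R,5R)-4-[3-(tert-butyldimethylsilyloxy)propyl]-4,6,6-trimethyl-2-(trimethylsilyloxy)bicyclo[3.1.1]hept-2-ene, via Grignard reagent 3 (not isolated)
Conditions: 2, Mg, THF, rt→40 °C; then CuBr·SMe2 (10 mol%), TMSCl, 1, THF, −78→−30 °C; Et3N, pentane, filtration
Reagents that add atoms: chlorotrimethylsilane, C[Si](C)(C)Cl
Why: Copper-catalysed, TMSCl-accelerated conjugate addition of a Grignard reagent to a β,β-disubstituted enone; the syn methyl of the CMe2 bridge shields one face of C4', so the chain should enter anti to the bridge and set the quaternary centre (4R, resident methyl syn to the bridge); the enolate is trapped as the only possible silyl enol ether because C1' is a bridgehead.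

Step 2
Reactants: 4 (1S,4R,5R)-4-[3-(tert-butyldimethylsilyloxy)propyl]-4,6,6-trimethyl-2-(trimethylsilyloxy)bicyclo[3.1.1]hept-2-ene
Product: 7 (1S,4R,5R)-4-[3-(tert-butyldimethylsilyloxy)propyl]-4,6,6-trimethyl-3-methylidenebicyclo[3.1.1]heptan-2-one, via Mannich base 5 (not isolated), via ammonium iodide 6 (not isolated)
Conditions: CH2=NMe2+ I−, CH2Cl2, rt; aq. NaHCO3 wash; crude 5: MeI, MeOH, rt; then aq. NaHCO3/CH2Cl2, rt
Reagents that add atoms: N,N-dimethylmethyleneiminium iodide (Eschenmoser's salt), C=[N+](C)C.[I-]
Why: Mukaiyama–Mannich reaction of the silyl enol ether, then quaternisation and E1cB elimination (classical α-methylenation); C3' ends sp2, so its transient configuration is irrelevant, and the exocyclic enone cannot move into the ring because C4' is quaternary and C1' a bridgehead.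

Step 3
Reactants: 7 (1S,4R,5R)-4-[3-(tert-butyldimethylsilyloxy)propyl]-4,6,6-trimethyl-3-methylidenebicyclo[3.1.1]heptan-2-one
Product: 8 (1S,2R,4R,5R)-4-[3-(tert-butyldimethylsilyloxy)propyl]-2,4,6,6-tetramethyl-3-methylidenebicyclo[3.1.1]heptan-2-ol
Conditions: MeLi, anhydrous CeCl3, THF, −78 °C; aq. NH4Cl
Reagents that add atoms: methyllithium, [Li]C
Why: Organocerium 1,2-addition to a hindered, non-enolisable enone (1,4-addition suppressed); attack anti to the CMe2 bridge should give the 2R carbinol with OH syn to the bridge; this centre becomes sp2 again later and serves to carry the future C3 methyl and to direct steps 4 and 6.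

Step 4
Reactants: 8 (1S,2R,4R,5R)-4-[3-(tert-butyldimethylsilyloxy)propyl]-2,4,6,6-tetramethyl-3-methylidenebicyclo[3.1.1]heptan-2-ol
Product: 10 (1S,2R,3R,4R,5R)-4-[3-(tert-butyldimethylsilyloxy)propyl]-3-(hydroxymethyl)-2,4,6,6-tetramethylbicyclo[3.1.1]heptan-2-ol, via alkylborane 9 (not isolated)
Conditions: 9-BBN (3 equiv), THF, 65 °C; then 3 M NaOH, 30% H2O2, 0 °C→rt
Reagents that add atoms: hydrogen peroxide, OO
Why: Hydroboration–oxidation with boron on the exocyclic CH2; hydrogen should reach C3' from the face anti to the CMe2 bridge (the sense known for β-pinene), so CH2OH ends syn to the bridge and cis to the C4' methyl (3R, ring C2 of the target); the tertiary O–B(9-BBN) group formed in the flask has no B–H, so it cannot deliver hydride to the wrong face and adds bulk there.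

Step 5
Reactants: 10 (1S,2R,3R,4R,5R)-4-[3-(tert-butyldimethylsilyloxy)propyl]-3-(hydroxymethyl)-2,4,6,6-tetramethylbicyclo[3.1.1]heptan-2-ol; 11 7-hydroxy-2H-chromen-2-one (umbelliferone)
Product: 12 7-{[(1S,2R,3R,4R,5R)-4-[3-(tert-butyldimethylsilyloxy)propyl]-2-hydroxy-2,4,6,6-tetramethylbicyclo[3.1.1]heptan-3-yl]methoxy}-2H-chromen-2-one
Conditions: PPh3, DIAD, THF, 0 °C→rt
Reagents that add atoms: none
Why: Mitsunobu etherification of an acidic phenol; only the primary alcohol can form a displaceable oxyphosphonium ion, the tertiary alcohol stays, and no stereocentre takes part.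

Step 6
Reactants: 12 7-{[(1S,2R,3R,4R,5R)-4-[3-(tert-butyldimethylsilyloxy)propyl]-2-hydroxy-2,4,6,6-tetramethylbicyclo[3.1.1]heptan-3-yl]methoxy}-2H-chromen-2-one
Product: 13 7-{[(1S,3R,4R,5R)-4-[3-(tert-butyldimethylsilyloxy)propyl]-4,6,6-trimethyl-2-methylidenebicyclo[3.1.1]heptan-3-yl]methoxy}-2H-chromen-2-one
Conditions: Burgess reagent (MeO2C–N−–SO2–N+Et3), toluene, 60 °C
Reagents that add atoms: none
Why: Burgess dehydration by syn elimination through the sulfamate ester; the C3'–H is trans to the C2'–O bond and C1' is a bridgehead, so only methyl hydrogens are syn and the exocyclic alkene should form regioselectively.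

Step 7
Reactants: 13 7-{[(1S,3R,4R,5R)-4-[3-(tert-butyldimethylsilyloxy)propyl]-4,6,6-trimethyl-2-methylidenebicyclo[3.1.1]heptan-3-yl]methoxy}-2H-chromen-2-one
Product: 14 7-{[(1R,5R,6R)-6-[3-(tert-butyldimethylsilyloxy)propyl]-2,6-dimethyl-5-(prop-1-en-2-yl)cyclohex-2-en-1-yl]methoxy}-2H-chromen-2-one
Conditions: Co(tBu4-salen)Cl (5 mol%), PhSiH3 (10 mol%), benzene, rt, argon
Reagents that add atoms: none
Why: Metal-hydride hydrogen-atom-transfer retro-cycloisomerisation; the closest known reaction type is the radical-clock ring opening of β-pinene-type methylidenecyclobutanes under cobalt-salen/silane alkene-isomerisation conditions. PhSiH3 turns the precatalyst into a trivalent cobalt hydride, which gives H• to the exocyclic CH2 of 13; this creates the C3 methyl of the target and a tertiary radical at C2'. β-Scission of the strained C1'–C6' bond follows (a tertiary radical forms and the cyclobutane strain is released, whereas scission of C1'–C7' would give a primary radical), producing the C1'=C2' ring alkene (target C3=C4) and a 2-propyl radical on C5'. Divalent cobalt then removes a methyl hydrogen, which gives the isopropenyl group and returns the cobalt hydride, so the step is a redox-neutral isomerisation catalytic in silane. No ring is closed: the four-membered ring C1'–C6'–C5'–C7' is opened and the six-membered ring C1'–C2'–C3'–C4'–C5'–C7' remains as the cyclohexene. No stereocentre is created; C5', C4' and C3' (target C6, C1, C2) are not radical sites and keep the configurations fixed on the bicycle in steps 1 and 4, so the all-cis triad is inherited. The step needs hydrogen abstraction from a methyl group and not from C5'–H (six methyl hydrogens against one methine hydrogen that is shielded by the quaternary neighbour, and the tetrasubstituted alternative suffers allylic strain), and hydrogen-atom transfer to the 1,1-disubstituted alkene and not to the coumarin alkene or the trisubstituted product alkene, both poor acceptors under these conditions. Abstraction of C3'–H at the first radical would only give an endocyclic alkene that takes hydrogen back on the open face anti to the bridge, restoring the same C3' configuration.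

Step 8
Reactants: 14 7-{[(1R,5R,6R)-6-[3-(tert-butyldimethylsilyloxy)propyl]-2,6-dimethyl-5-(prop-1-en-2-yl)cyclohex-2-en-1-yl]methoxy}-2H-chromen-2-one
Product: 15 7-{[(1R,5R,6R)-6-(3-hydroxypropyl)-2,6-dimethyl-5-(prop-1-en-2-yl)cyclohex-2-en-1-yl]methoxy}-2H-chromen-2-one
Conditions: TBAF, AcOH, THF, 0 °C→rt
Reagents that add atoms: none
Why: Fluoride-mediated cleavage of a primary silyl ether; the acetic acid buffer keeps the medium from opening the coumarin lactone, and the alkenes and stereocentres are not involved.

Step 9
Reactants: 15 7-{[(1R,5R,6R)-6-(3-hydroxypropyl)-2,6-dimethyl-5-(prop-1-en-2-yl)cyclohex-2-en-1-yl]methoxy}-2H-chromen-2-one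
Product: 16 3-[(1R,2R,6R)-1,3-dimethyl-2-{[(2-oxo-2H-chromen-7-yl)oxy]methyl}-6-(prop-1-en-2-yl)cyclohex-3-en-1-yl]propanoic acid
Conditions: TEMPO (20 mol%), PhI(OAc)2 (2.5 equiv), MeCN/H2O 1:1, rt
Reagents that add atoms: water, O
Why: Oxoammonium (TEMPO/PhI(OAc)2) oxidation of a primary alcohol through the aldehyde hydrate to the acid; the conditions are known to spare isolated alkenes, aryl ethers and lactones, and no stereocentre is α to the new carboxyl group.

## Compound list

1 | (1S,5S)-4,6,6-trimethylbicyclo[3.1.1]hept-3-en-2-one, (−)-verbenone | CC1=CC(=O)[C@H]2C[C@@H]1C2(C)C | starting material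
2 | (3-bromopropoxy)(tert-butyl)dimethylsilane | BrCCCO[Si](C)(C)C(C)(C)C | starting material
3 | {3-[(tert-butyldimethylsilyl)oxy]propyl}magnesium bromide | CC(C)(C)[Si](C)(C)OCCC[Mg]Br | intermediate (not isolated)
4 | (1S,4R,5R)-4-[3-(tert-butyldimethylsilyloxy)propyl]-4,6,6-trimethyl-2-(trimethylsilyloxy)bicyclo[3.1.1]hept-2-ene | C[C@]1(CCCO[Si](C)(C)C(C)(C)C)C=C(O[Si](C)(C)C)[C@H]2C[C@@H]1C2(C)C | intermediate
5 | (1S,3S,4R,5R)-4-[3-(tert-butyldimethylsilyloxy)propyl]-3-[(dimethylamino)methyl]-4,6,6-trimethylbicyclo[3.1.1]heptan-2-one | C[C@]1(CCCO[Si](C)(C)C(C)(C)C)[C@@H](CN(C)C)C(=O)[C@H]2C[C@@H]1C2(C)C | intermediate (not isolated)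
6 | {[(1S,3S,4R,5R)-4-[3-(tert-butyldimethylsilyloxy)propyl]-4,6,6-trimethyl-2-oxobicyclo[3.1.1]heptan-3-yl]methyl}trimethylammonium iodide | C[C@]1(CCCO[Si](C)(C)C(C)(C)C)[C@@H](C[N+](C)(C)C)C(=O)[C@H]2C[C@@H]1C2(C)C.[I-] | intermediate (not isolated)
7 | (1S,4R,5R)-4-[3-(tert-butyldimethylsilyloxy)propyl]-4,6,6-trimethyl-3-methylidenebicyclo[3.1.1]heptan-2-one | C[C@]1(CCCO[Si](C)(C)C(C)(C)C)C(=C)C(=O)[C@H]2C[C@@H]1C2(C)C | intermediate
8 | (1S,2R,4R,5R)-4-[3-(tert-butyldimethylsilyloxy)propyl]-2,4,6,6-tetramethyl-3-methylidenebicyclo[3.1.1]heptan-2-ol (OH syn to the CMe2 bridge) | C[C@]1(CCCO[Si](C)(C)C(C)(C)C)C(=C)[C@](C)(O)[C@H]2C[C@@H]1C2(C)C | intermediate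
9 | B-alkyl-9-borabicyclo[3.3.1]nonane from 8, boron on the former exocyclic carbon, C3'–H anti to the CMe2 bridge (tertiary OH drawn free) | C[C@]1(CCCO[Si](C)(C)C(C)(C)C)[C@H](CB3C4CCCC3CCC4)[C@](C)(O)[C@H]2C[C@@H]1C2(C)C | intermediate (not isolated)
10 | (1S,2R,3R,4R,5R)-4-[3-(tert-butyldimethylsilyloxy)propyl]-3-(hydroxymethyl)-2,4,6,6-tetramethylbicyclo[3.1.1]heptan-2-ol | C[C@]1(CCCO[Si](C)(C)C(C)(C)C)[C@H](CO)[C@](C)(O)[C@H]2C[C@@H]1C2(C)C | intermediate
11 | 7-hydroxy-2H-chromen-2-one (umbelliferone) | O=c1ccc2ccc(O)cc2o1 | starting material
12 | 7-{[(1S,2R,3R,4R,5R)-4-[3-(tert-butyldimethylsilyloxy)propyl]-2-hydroxy-2,4,6,6-tetramethylbicyclo[3.1.1]heptan-3-yl]methoxy}-2H-chromen-2-one | C[C@]1(CCCO[Si](C)(C)C(C)(C)C)[C@H](COc3ccc4ccc(=O)oc4c3)[C@](C)(O)[C@H]2C[C@@H]1C2(C)C | intermediate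
13 | 7-{[(1S,3R,4R,5R)-4-[3-(tert-butyldimethylsilyloxy)propyl]-4,6,6-trimethyl-2-methylidenebicyclo[3.1.1]heptan-3-yl]methoxy}-2H-chromen-2-one | C[C@]1(CCCO[Si](C)(C)C(C)(C)C)[C@H](COc3ccc4ccc(=O)oc4c3)C(=C)[C@H]2C[C@@H]1C2(C)C | intermediate
14 | 7-{[(1R,5R,6R)-6-[3-(tert-butyldimethylsilyloxy)propyl]-2,6-dimethyl-5-(prop-1-en-2-yl)cyclohex-2-en-1-yl]methoxy}-2H-chromen-2-one | C=C(C)[C@H]1CC=C(C)[C@@H](COc2ccc3ccc(=O)oc3c2)[C@]1(C)CCCO[Si](C)(C)C(C)(C)C | intermediate
15 | 7-{[(1R,5R,6R)-6-(3-hydroxypropyl)-2,6-dimethyl-5-(prop-1-en-2-yl)cyclohex-2-en-1-yl]methoxy}-2H-chromen-2-one | C=C(C)[C@H]1CC=C(C)[C@@H](COc2ccc3ccc(=O)oc3c2)[C@]1(C)CCCO | intermediate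
16 | 3-[(1R,2R,6R)-1,3-dimethyl-2-{[(2-oxo-2H-chromen-7-yl)oxy]methyl}-6-(prop-1-en-2-yl)cyclohex-3-en-1-yl]propanoic acid (CNP0103683.1) | C=C(C)[C@H]1CC=C(C)[C@@H](COc2ccc3ccc(=O)oc3c2)[C@]1(C)CCC(=O)O | target

## Step count and least certain steps

Total step count: 9. Longest linear sequence: 9 steps (1 to 16; 2 and 11 enter as purchased compounds).

**Step 7 (key step).** What may go wrong:
- over-isomerisation, in which the cobalt hydride re-enters the isopropenyl group and drains it to the isopropylidene isomer (loss of the C6 stereocentre) or moves the ring alkene;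
- net hydrogenation if silane is not kept catalytic;
- hydrogen-atom transfer to the coumarin alkene.

Fallback (polar instead of radical opening of the same bond): set out from 13 and treat it with dilute aqueous acid (chloroacetic acid in wet acetone, rt). This is the pinene-to-terpineol type hydration with cyclobutane opening and should give 7-{[(1R,5S,6S)-6-[3-(tert-butyldimethylsilyloxy)propyl]-5-(2-hydroxypropan-2-yl)-2,6-dimethylcyclohex-2-en-1-yl]methoxy}-2H-chromen-2-one F1. Burgess dehydration of F1 (toluene, 50 °C), in which the hindered methine hydrogen next to the quaternary carbon is the disfavoured partner, then leads back to the route at 14.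

**Step 4.** What may go wrong: poor facial selectivity in hydrogen delivery to C3' (both faces are flanked by substituents on C2' and C4'; only the bridge differentiates them), or sluggish addition of the bulky borane to a doubly neopentyl alkene. Fallback (radical instead of four-centre delivery): set out from 8 and epoxidise the exocyclic alkene (mCPBA, NaHCO3, CH2Cl2, 0 °C) to the spiro-epoxide (1S,2R,4R,5R)-4-[3-(tert-butyldimethylsilyloxy)propyl]-2,4,6,6-tetramethylspiro[bicyclo[3.1.1]heptane-3,2'-oxiran]-2-ol F2. Either epoxide epimer serves; the oxygen-anti one is drawn. Open it reductively with Cp2TiCl (trivalent titanium, from Cp2TiCl2 and Zn) and 1,4-cyclohexadiene in THF. The planar C3' radical should take its hydrogen from a small donor on the open face anti to the bridge, and the primary titanium alkoxide gives 10 on work-up, where the route is rejoined.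

**Step 6.** What may go wrong: ionisation of the tertiary sulfamate instead of syn elimination (pinyl cation, skeletal rearrangement or premature ring opening), or slow sulfamoylation of the hindered hydroxyl. Fallback (Peterson olefination in place of dehydration, regiospecific by construction): set out from 7.
- Add Me3SiCH2Li/CeCl3 (THF, −78 °C) to give (1S,2R,4R,5R)-4-[3-(tert-butyldimethylsilyloxy)propyl]-4,6,6-trimethyl-3-methylidene-2-[(trimethylsilyl)methyl]bicyclo[3.1.1]heptan-2-ol F3.
- Hydroborate and oxidise as in step 4 to (1S,2R,3R,4R,5R)-4-[3-(tert-butyldimethylsilyloxy)propyl]-3-(hydroxymethyl)-4,6,6-trimethyl-2-[(trimethylsilyl)methyl]bicyclo[3.1.1]heptan-2-ol F4.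
- Etherify with 11 as in step 5 to 7-{[(1S,2R,3R,4R,5R)-4-[3-(tert-butyldimethylsilyloxy)propyl]-2-hydroxy-4,6,6-trimethyl-2-[(trimethylsilyl)methyl]bicyclo[3.1.1]heptan-3-yl]methoxy}-2H-chromen-2-one F5.
- Eliminate with KH in THF (0 °C→rt, mild acidic work-up to reclose any opened lactone), which comes back to the route at 13.

The larger CH2SiMe3 group on the anti face makes the hydroboration of F3 less certain than that of 8, which is why this is the fallback and not the main line.

**Step 5.** What may go wrong: slow displacement at the β-branched primary carbon, so that the oxyphosphonium ion is diverted to elimination or to attack by the neighbouring tertiary hydroxyl. Fallback (the other C–O bond is formed): set out from 10 and couple its primary alcohol with purchased 7-bromo-2H-chromen-2-one under palladium catalysis ([Pd(allyl)Cl]2, tBuBrettPhos, Cs2CO3, toluene, 80 °C). The tertiary alcohol is too hindered to compete, and the product is 12 directly; this detour makes no new compound (F0).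

## Further compounds

F1 | step 7 | 7-{[(1R,5S,6S)-6-[3-(tert-butyldimethylsilyloxy)propyl]-5-(2-hydroxypropan-2-yl)-2,6-dimethylcyclohex-2-en-1-yl]methoxy}-2H-chromen-2-one | CC(C)(O)[C@H]1CC=C(C)[C@@H](COc2ccc3ccc(=O)oc3c2)[C@]1(C)CCCO[Si](C)(C)C(C)(C)C
F2 | step 4 | (1S,2R,4R,5R)-4-[3-(tert-butyldimethylsilyloxy)propyl]-2,4,6,6-tetramethylspiro[bicyclo[3.1.1]heptane-3,2'-oxiran]-2-ol, epoxide oxygen anti to the CMe2 bridge | C[C@]1(CCCO[Si](C)(C)C(C)(C)C)[C@]3(CO3)[C@](C)(O)[C@H]2C[C@@H]1C2(C)C
F3 | step 6 | (1S,2R,4R,5R)-4-[3-(tert-butyldimethylsilyloxy)propyl]-4,6,6-trimethyl-3-methylidene-2-[(trimethylsilyl)methyl]bicyclo[3.1.1]heptan-2-ol | C[C@]1(CCCO[Si](C)(C)C(C)(C)C)C(=C)[C@](C[Si](C)(C)C)(O)[C@H]2C[C@@H]1C2(C)C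
F4 | step 6 | (1S,2R,3R,4R,5R)-4-[3-(tert-butyldimethylsilyloxy)propyl]-3-(hydroxymethyl)-4,6,6-trimethyl-2-[(trimethylsilyl)methyl]bicyclo[3.1.1]heptan-2-ol | C[C@]1(CCCO[Si](C)(C)C(C)(C)C)[C@H](CO)[C@](C[Si](C)(C)C)(O)[C@H]2C[C@@H]1C2(C)C
F5 | step 6 | 7-{[(1S,2R,3R,4R,5R)-4-[3-(tert-butyldimethylsilyloxy)propyl]-2-hydroxy-4,6,6-trimethyl-2-[(trimethylsilyl)methyl]bicyclo[3.1.1]heptan-3-yl]methoxy}-2H-chromen-2-one | C[C@]1(CCCO[Si](C)(C)C(C)(C)C)[C@H](COc3ccc4ccc(=O)oc4c3)[C@](C[Si](C)(C)C)(O)[C@H]2C[C@@H]1C2(C)C
F0 | step 5 | none | none
A1 | alternative 1 | methyl 3-[(1R,6R)-1,3-dimethyl-2-oxo-6-(prop-1-en-2-yl)cyclohex-3-en-1-yl]propanoate | C=C(C)[C@H]1CC=C(C)C(=O)[C@]1(C)CCC(=O)OC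
A2 | alternative 1 | methyl 3-[(1R,2R,6R)-2-formyl-1,3-dimethyl-6-(prop-1-en-2-yl)cyclohex-3-en-1-yl]propanoate | C=C(C)[C@H]1CC=C(C)[C@@H](C=O)[C@]1(C)CCC(=O)OC
A3 | alternative 2 | 7-{[(2E,6E)-9-[(2R)-3,3-dimethyloxiran-2-yl]-3,7-dimethylnona-2,6-dien-1-yl]oxy}-2H-chromen-2-one | CC1(C)O[C@@H]1CC/C(C)=C/CC/C(C)=C/COc1ccc2ccc(=O)oc2c1
A4 | alternative 2 | 7-{[(1R,4aS,8aR)-2,5,5,8a-tetramethyl-6-oxo-1,4,4a,5,6,7,8,8a-octahydronaphthalen-1-yl]methoxy}-2H-chromen-2-one | CC1(C)[C@H]2CC=C(C)[C@@H](COc3ccc4ccc(=O)oc4c3)[C@]2(C)CCC1=O
A5 | alternative 2 | 3-[(1R,2R,6R)-1,3-dimethyl-2-{[(2-oxo-2H-chromen-7-yl)oxy]methyl}-6-(prop-1-en-2-yl)cyclohex-3-en-1-yl]propanenitrile | C=C(C)[C@H]1CC=C(C)[C@@H](COc2ccc3ccc(=O)oc3c2)[C@]1(C)CCC#N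
A6 | alternative 3 | tributyl({[(1R,4S,5R)-4-[3-(tert-butyldimethylsilyloxy)propyl]-2,4-dimethyl-5-(prop-1-en-2-yl)cyclohex-2-en-1-yl]oxy}methyl)stannane | C=C(C)[C@H]1C[C@@H](OC[Sn](CCCC)(CCCC)CCCC)C(C)=C[C@]1(C)CCCO[Si](C)(C)C(C)(C)C
A7 | alternative 3 | (4S,5R)-4-[3-(tert-butyldimethylsilyloxy)propyl]-2,4-dimethyl-5-(prop-1-en-2-yl)cyclohex-2-en-1-one | C=C(C)[C@H]1CC(=O)C(C)=C[C@]1(C)CCCO[Si](C)(C)C(C)(C)C
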